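Readings and results were computed for substances that don't exist; noise was put on by code.

The vessel was closed, stirred and isothermal, and I had to say what stood in it at 8.0 d and what each remedy could add.

all flasks: starting material 0.10 M; impurity 12 mM

| charge | second substrate | reagent | free catalyst | temperature | remark | time |
|---|---|---|---|---|---|---|
| Wednesday's | 0.050 M | 0.20 M | 7.9 mM | 35 °C | the very flask that is asked about, followed so far |  |
| Thursday's | 0.050 M | 0.20 M | 4 mM | 41 °C | run made earlier |  |
| flask | 0.0500 M | 0.200 M | 7.9 mM | 35 °C |  | 8.0 d |

- Wednesday's (time / d: target / %): 0.417: 16.1; 1.25: 23.5; 2.00: 24.2; 3.00: 24.2; 5.00: 24.9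
- Thursday's (time / d: target / %): 4.00: 10.3; 8.00: 10.6; 10.0: 10.1; 15.0: 10.1; 20.0: 10.8

(each reading ± 0.5 percentage points)

- north: at 8.0 d add free catalyst, 100% of the amount charged, then wait 2.5 d
- west: change nothing and wait 2.5 d more
- south-east: at 8.0 d add reagent, 50.0% of the amount charged, then wait 2.5 d
- north-east: at 8.0 d take out 90% of the target then present, then wait 2.5 d
- east: at 8.0 d raise the temperature by 25 K, then wait 2.5 d

- removed target is counted in
- on the list of suspects stand: free catalyst + impurity -> spent catalyst; starting material + free catalyst <-> catalyst intermediate A; reagent + catalyst intermediate B -> free catalyst + second product; second substrate + free catalyst <-> catalyst intermediate B; reagent + catalyst intermediate A -> free catalyst + target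
- additions bring no volume worth counting

1. target, in percent of the starting material first charged, at 8.0 d
2. the remedy with the largest gain of target, or "none" below 2 percentage points (north / west / south-east / north-east / east / none)
3. target present, with what was taken out counted in, in percent of the starting material first charged, after south-east
4. target present, with what was taken out counted in, in percent of the starting material first charged, after east

The readings formed a ladder of times. Wednesday's flask levelled off at a mean of 24.4%, and its first reading put the half-life of that approach at 0.269 d. On the next rung, the pace of that first interval, held steady, gave 2.59 d for the whole starting material charged, which is longer than that half-life. The asked time stood 1.47 decades above the half-life, so by my reckoning the live share of catalyst was down to 1.09 × 10⁻⁹. Wednesday's target therefore levelled off with 75.6% of the starting material not turned into target.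

So I took the rule from the suspects. Let C be free catalyst, Y impurity and A starting material. Suppose target forms at k_c A C and catalyst dies at k_d Y C. Then C cancels, and with A roughly constant each e-fold fall of Y yields the same target, ρ = k_c A/k_d. The charge of free catalyst is smaller than that of impurity, so Y falls by the catalyst charged. The plateau is thus ρL, with L = ln(Y₀/(Y₀ − C₀)) = 1.07. Wednesday's plateau gave the poison yield ρ = 22.8 mM, as a reading. Thursday's hotter run, with its mean of 10.4%, gave 25.6 mM.

I committed to the plateau at 8.0 d, unchanged by waiting, reagent, heat or removal of target. Fresh catalyst was the exception: the impurity left was 4.10 mM, less than a second charge.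

The forecast said 24.5% now, north as best, 24.5% after south-east and 24.6% after east, on the ground that “Only fresh catalyst helps.”

The flask gave 24.0%, north gained 56 percentage points, and south-east and east stayed at 24.0% and 24.0%.

    free catalyst + impurity → spent catalyst (k = 0.00667 L mol⁻¹ s⁻¹, Ea = 72.0 kJ mol⁻¹)
    starting material + free catalyst ⇌ catalyst intermediate A (K = 1210 L mol⁻¹, k = 0.00171 L mol⁻¹ s⁻¹, Ea = 77.0 kJ mol⁻¹, ΔH = −76.0 kJ mol⁻¹)
    reagent + catalyst intermediate B → free catalyst + second product (k = 0.00259 L mol⁻¹ s⁻¹, Ea = 78.0 kJ mol⁻¹)
    second substrate + free catalyst ⇌ catalyst intermediate B (K = 2210 L mol⁻¹, k = 0.00137 L mol⁻¹ s⁻¹, Ea = 72.0 kJ mol⁻¹, ΔH = −44.0 kJ mol⁻¹)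
    reagent + catalyst intermediate A → free catalyst + target (k = 0.00481 L mol⁻¹ s⁻¹, Ea = 78.0 kJ mol⁻¹)
    (constants at 35 °C)

At the charges, free catalyst met starting material 2.14 times as fast as impurity, forward steps alone. By 4.00 d spent catalyst stood at >99.9%, with 34.2% of the impurity left, and ρ with that remainder gives 24.4%. For a neighbour flask charged with 0.0032 M of free catalyst, ρ gives 7.06%, and that flask held 7.63%.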